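The four readings of the alpha run at 2.50 h add up to 98.7 %, within scatter of the starting material charged, so starting material that disappears stands as intermediate, isomer of the product or target.

| flask | starting material | reagent | remark | time |
|---|---|---|---|---|
| theta | 0.80 M | 0.33 M | run made earlier |  |
| alpha | 0.80 M | 0.82 M | run made earlier |  |
| alder | 0.80 M | 0.720 M |  | 2.5 h |
| cedar | 0.80 M | 0.480 M |  | 2.5 h |
| larch | 0.80 M | 1.10 M |  | 2.5 h |

| run | time / h | intermediate / % | isomer of the product / % | starting material / % | target / % |
|---|---|---|---|---|---|
| theta | 0.167 | 18.2 | 3.6 | 78.8 | 4.1 |
| theta | 0.500 | 16.5 | 8.2 | 62.0 | 9.4 |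
| theta | 0.833 | 15.3 | 13.5 | 61.1 | 11.3 |
| theta | 1.33 | 13.7 | 17.6 | 58.3 | 10.2 |
| theta | 2.00 | 11.5 | 20.8 | 60.6 | 8.4 |
| theta | 2.50 | 11.7 | 21.0 | 57.7 | 6.3 |
| alpha | 0.167 | 36.5 | 4.9 | 50.3 | 9.4 |
| alpha | 0.500 | 37.0 | 18.5 | 25.6 | 21.5 |
| alpha | 0.833 | 32.2 | 29.6 | 15.1 | 22.9 |
| alpha | 1.33 | 28.8 | 37.0 | 9.0 | 19.5 |
| alpha | 2.00 | 25.9 | 48.9 | 7.4 | 18.6 |
| alpha | 2.50 | 24.8 | 50.7 | 6.1 | 17.1 |

(readings scatter by 1 percentage point)



- which of these there is most of at the end, counted by the starting material in it, alder (target / isomer of the product / starting material / intermediate)
- which of these there is most of at the end, counted by the starting material in it, cedar (target / isomer of the product / starting material / intermediate)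
- which of these there is most of at the end, counted by the starting material in it, larch (target / isomer of the product / starting material / intermediate)
- final amount of the leader among these, as a percentage of the starting material charged, in alder
- final amount of the leader among these, as a percentage of the starting material charged, in cedar
- final amount of the leader among these, as a percentage of the starting material charged, in larch

Two numbers seem not to fit. From the alpha run to the theta run the reagent charge falls by a factor of 2.48, yet the starting material left at 2.50 h rises by a factor of 9.46, to 57.7 %.

The reckoning treats the reagent step as finished and asks what it leaves. The theta run lost 0.338 M of starting material against 0.33 M of reagent, which reads as one to one. So: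

floor = 1 − c(reagent)/c(starting material)

theta: 58.8 %
alder: 10.0 %
cedar: 40.0 %

This floor is the share of the starting material left unreacted when the reagent, here the limiting reagent, has been used one to one. The theta run reads 61.1 % at 0.833 h, a third of the way to the end, and 57.7 % at 2.50 h, so its late readings lie on both sides of its floor . The alpha run and larch each have more reagent than starting material , so neither has a floor above zero, and the alpha run's starting material reads 9.0 % at 1.33 h and 6.1 % at 2.50 h.

The isomer of the product reads as 54.0 % of the converted material in the alpha run and 49.6 % in the theta run. With the higher share: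

alder: 48.6 %
cedar: 32.4 %
larch: 54.0 %

So the reckoning puts the isomer of the product in the lead in alder and larch, and in cedar it stays below the floor, so starting material leads there.

The forecast names isomer of the product at 47 % for alder, starting material at 40 % for cedar and isomer of the product at 55 % for larch, with “the reagent is consumed 1:1”; its alder figure stands below the one reckoned here and its larch figure above it.

Alder ends with isomer of the product at 47.3 %, cedar with starting material at 40.1 % and larch with isomer of the product at 55.3 %. Cedar's starting material stands 0.100 percentage points from its floor of 40.0 %, while its reagent is down to 0.13 % of its own charge, less than the 40 % of its charge that the starting material keeps.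

    intermediate ⇌ isomer of the product (K = 2.50, k = 3.30 × 10⁻⁴ s⁻¹)
    starting material + reagent → intermediate + by-product (k = 0.00200 M⁻¹ s⁻¹)
    crystals ⇌ by-product, rate k3*(cs3 - [by-product]) while solid is left; crystals form when [by-product] > cs3 (solubility = 0.300 M, k = 0.0640 s⁻¹)
    intermediate ⇌ target (K = 0.670, k = 7.00 × 10⁻⁴ s⁻¹)

A neighbour of larch, charged with 2.0 M of starting material against larch's 1.10 M of reagent, has a floor of 45.0 %, and it ends with starting material leading at 45.0 %.

The data are simulated for substances that don't exist, and the scatter is random.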